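Everything rests on cutting the C5–C6 bond of flavanone ring A, so that the hindered C6–C8'' axis is traced back to a simple benzylic CH2 on C8'' of apigenin. C6 sits between the oxygenated carbons C5 and C7, and ring A carries oxygen at C5, C7 and C8a, the 1,3,5-pattern of a folded triketide. In one operation, a Claisen (Dieckmann-type) condensation of the benzylic carbon onto the ester carbon closes ring A and aromatises it to the 2-arylphloroglucinol 14. Its precursor 12 is methyl 3,5-dioxohexanoate bearing tris-MOM-protected apigenin at C6. Ring C of the flavanone is then annulated through the para oxygen.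

Key step: step 7

Remarks on the chemistry
- Numbering: flavanone atoms are unprimed (its B ring primed); flavone atoms are double-primed (its B ring triple-primed). MOM = methoxymethyl. "Tris-MOM-apigenin-8''-yl" means 5,7-bis(methoxymethoxy)-2-[4-(methoxymethoxy)phenyl]-4-oxo-4H-chromen-8-yl.
- Assumption: the target SMILES fixes only C2 (S) and leaves the configuration of the hindered C6–C8'' axis open; no step controls this axis, and compounds 18–27 are taken as the mixture of rotamers about it.
- Diketo ester 12 is drawn in its triketo form although it should exist mainly as enol tautomers; it is not chromatographed on silica, which would promote lactonisation.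

Step 1
Reactants: 1 apigenin; 2 allyl bromide
Product: 3 7''-O-allylapigenin
Conditions: K2CO3 (1.1 equiv), 2 (1.05 equiv), DMF, 0 → 25 °C
Reagents that add atoms: none
Why: Williamson etherification should go to O7'' because the 7''-hydroxyl, para to the C4'' carbonyl, is the most acidic phenol, the 5''-hydroxyl is held in a hydrogen bond to C4''=O, and one equivalent of base and halide limits reaction at O4'''.

Step 2
Reactants: 3 7''-O-allylapigenin
Product: 5 8''-allylapigenin, via cyclohexadienone 4 (not isolated)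
Conditions: N,N-diethylaniline, 200 °C, Ar
Reagents that add atoms: none
Why: Aromatic Claisen rearrangement, a [3,3]-sigmatropic shift through dienone 4 followed by enolisation, should deliver the allyl group mainly to C8'' because the C7''–C8'' bond of the benzopyranone has the higher double-bond character, any C6'' isomer being removed by chromatography.

Step 3
Reactants: 5 8''-allylapigenin
Product: 6 8''-allyl-5'',7'',4'''-tris(methoxymethyl)apigenin
Conditions: NaH (4 equiv), MOMCl (4 equiv), DMF, 0 → 25 °C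
Reagents that add atoms: chloromethyl methyl ether, COCCl
Why: Exhaustive Williamson-type O-alkylation with NaH, which also breaks the chelate of the 5''-hydroxyl, should cap all three phenols as base-stable MOM acetals before the carbanion chemistry.

Step 4
Reactants: 6 8''-allyl-5'',7'',4'''-tris(methoxymethyl)apigenin
Product: 8 (tris-MOM-apigenin-8''-yl)acetaldehyde, via vicinal diol 7 (not isolated)
Conditions: OsO4 (2 mol%), NaIO4 (4 equiv), 2,6-lutidine (2 equiv), 1,4-dioxane–H2O (3:1), 25 °C
Reagents that add atoms: sodium periodate, [Na+].[O-][I](=O)(=O)=O (source of the aldehyde oxygen); osmium tetroxide, O=[Os](=O)(=O)=O (catalytic oxygen carrier)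
Why: Lemieux–Johnson oxidation, in which OsO4 dihydroxylates the electron-rich terminal alkene far faster than the electron-poor C2''=C3'' bond and NaIO4 cleaves diol 7 in the same flask, with 2,6-lutidine buffering the medium so that the MOM acetals and the enolisable aldehyde survive.

Step 5
Reactants: 8 (tris-MOM-apigenin-8''-yl)acetaldehyde; 9 methyl acetoacetate
Product: 11 methyl 5-hydroxy-3-oxo-6-(tris-MOM-apigenin-8''-yl)hexanoate (racemic), via acetoacetate dianion 10 (not isolated)
Conditions: 9 (2.5 equiv), NaH (2.5 equiv), THF, 0 °C; n-BuLi (2.5 equiv), 0 °C; then 8, −78 °C; aq. NH4Cl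
Reagents that add atoms: none
Why: Aldol addition of the acetoacetate dianion through its more nucleophilic terminal carbon to the aldehyde at low temperature should outrun enolisation and leave the vinylogous-ester carbonyl C4'' untouched; the new carbinol centre is racemic and is destroyed in step 6.

Step 6
Reactants: 11 methyl 5-hydroxy-3-oxo-6-(tris-MOM-apigenin-8''-yl)hexanoate
Product: 12 methyl 3,5-dioxo-6-(tris-MOM-apigenin-8''-yl)hexanoate
Conditions: IBX (2 equiv), EtOAc, 75 °C; filtered and used crude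
Reagents that add atoms: none
Why: IBX oxidation of a beta-hydroxy ketone to the 1,3-diketone under neutral conditions should give the triketide 12 without touching the acetals, and the crude product is used at once to avoid lactonisation.

Step 7
Reactants: 12 methyl 3,5-dioxo-6-(tris-MOM-apigenin-8''-yl)hexanoate
Product: 14 8''-(2,4,6-trihydroxyphenyl)-5'',7'',4'''-tris(methoxymethyl)apigenin, via cyclohexanetrione 13 (not isolated)
Conditions: NaOMe (6 equiv), degassed MeOH–THF (3:1), 65 °C, Ar; then aq. NaH2PO4 to pH 6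
Reagents that add atoms: none
Why: Methoxide equilibrates the enolates of 12, and only the minor benzylic C6 enolate of the C5 ketone (hexanoate numbering) can reach the ester carbon C1 through a six-membered transition state; addition and loss of methoxide give trione 13, which enolises at once to the phloroglucinol, so that the bond destined to be C5–C6 of ring A is formed. The closest known reaction type is the base-induced Claisen (Dieckmann-type) cyclisation of 3,5-dioxoalkanoates, or of their 4-hydroxy-2-pyranone forms, to phloroglucinols. Ring A closes in the 6-(enolendo)-exo-trig mode, because the enolate C5=C6 bond lies inside the ring being formed. No stereocentre is created, and the new ring is symmetric about the biaryl bond, so the axis is not yet stereogenic. The step needs C-acylation by C6 to prevail over O-acylation by the C5 enolate oxygen: the lactone from O-acylation is reopened by methoxide, whereas the carbocycle is withdrawn irreversibly as the aromatic phloroglucinolate, and C2 and C4 cannot reach C1 in a ring of workable size.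

Step 8
Reactants: 14 8''-(2,4,6-trihydroxyphenyl)-5'',7'',4'''-tris(methoxymethyl)apigenin
Product: 15 8''-[2,6-dihydroxy-4-(triisopropylsilyloxy)phenyl]-5'',7'',4'''-tris(methoxymethyl)apigenin
Conditions: TIPSCl (1.05 equiv), imidazole (2.5 equiv), DMF, −20 → 0 °C
Reagents that add atoms: chlorotriisopropylsilane, CC(C)[Si](Cl)(C(C)C)C(C)C
Why: Silylation of phenols with a bulky chlorosilane is governed by steric access, so the para hydroxyl with two ortho hydrogens should react ahead of the two hydroxyls that flank the perpendicular flavone ring.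

Step 9
Reactants: 15 8''-[2,6-dihydroxy-4-(triisopropylsilyloxy)phenyl]-5'',7'',4'''-tris(methoxymethyl)apigenin
Product: 16 8''-[2,6-bis(methoxymethoxy)-4-(triisopropylsilyloxy)phenyl]-5'',7'',4'''-tris(methoxymethyl)apigenin
Conditions: MOMCl (4 equiv), i-Pr2NEt (5 equiv), CH2Cl2, 40 °C
Reagents that add atoms: chloromethyl methyl ether, COCCl
Why: Williamson-type acetalisation with the small electrophile MOMCl under amine base should cap both hindered flanking phenols while the aryl silyl ether, which could migrate under alkoxide conditions, stays in place.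

Step 10
Reactants: 16 8''-[2,6-bis(methoxymethoxy)-4-(triisopropylsilyloxy)phenyl]-5'',7'',4'''-tris(methoxymethyl)apigenin
Product: 18 8''-[4-hydroxy-3-iodo-2,6-bis(methoxymethoxy)phenyl]-5'',7'',4'''-tris(methoxymethyl)apigenin, via phenoxide 17 (not isolated)
Conditions: TBAF (1.1 equiv), THF, 0 °C; then NIS (1.0 equiv), −40 → 0 °C; aq. Na2S2O3, NH4Cl
Reagents that add atoms: N-iodosuccinimide, O=C1CCC(=O)N1I
Why: Fluoride-induced desilylation frees phenoxide 17, whose ring is by far the most electron-rich arene present, so electrophilic iodination with one equivalent of NIS should occur ortho to the oxide at one of the two equivalent free positions, the para position being blocked by the flavone.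

Step 11
Reactants: 18 8''-[4-hydroxy-3-iodo-2,6-bis(methoxymethoxy)phenyl]-5'',7'',4'''-tris(methoxymethyl)apigenin; 19 tributyl(1-ethoxyvinyl)stannane
Product: 21 8''-[3-acetyl-4-hydroxy-2,6-bis(methoxymethoxy)phenyl]-5'',7'',4'''-tris(methoxymethyl)apigenin, via enol ether 20 (not isolated)
Conditions: 19 (1.5 equiv), PdCl2(PPh3)2 (5 mol%), toluene, 100 °C; then 10% aq. citric acid, THF, 25 °C
Reagents that add atoms: water, O
Why: Stille coupling of the aryl iodide with the 1-ethoxyvinylstannane, an acetyl anion equivalent, followed by mild hydrolysis of enol ether 20 should install the acetyl group ortho to the free hydroxyl without any Lewis acid, so that all MOM groups survive.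

Step 12
Reactants: 22 4-hydroxybenzaldehyde
Product: 23 4-(methoxymethoxy)benzaldehyde
Conditions: MOMCl (1.3 equiv), i-Pr2NEt (1.5 equiv), CH2Cl2, 0 → 25 °C
Reagents that add atoms: chloromethyl methyl ether, COCCl
Why: Routine Williamson-type MOM protection of the phenol, so that the aldehyde can be used in the basic condensation.

Step 13
Reactants: 21 8''-[3-acetyl-4-hydroxy-2,6-bis(methoxymethoxy)phenyl]-5'',7'',4'''-tris(methoxymethyl)apigenin; 23 4-(methoxymethoxy)benzaldehyde
Product: 25 (E)-2'-hydroxychalcone bearing the tris-MOM-apigenin-8''-yl group, via aldol adduct 24 (not isolated)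
Conditions: 23 (1.5 equiv), Ba(OH)2·8H2O (3 equiv), MeOH, 40 °C
Reagents that add atoms: none
Why: Claisen–Schmidt condensation (aldol addition to 24, then E1cB dehydration) of the methyl ketone with the non-enolisable aldehyde should give the E-chalcone, whose only free hydroxyl is the one destined to become O1.

Step 14
Reactants: 25 (E)-2'-hydroxychalcone bearing the tris-MOM-apigenin-8''-yl group
Product: 26 (2S)-hexakis(methoxymethyl) ether of the target flavanone–flavone
Conditions: quinine- or quinidine-derived 3,5-bis(trifluoromethyl)phenyl thiourea (20 mol%; one pseudoenantiomer, chosen for 2S), toluene, 0 °C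
Reagents that add atoms: none
Why: Bifunctional amine–thiourea catalysis of the intramolecular oxa-Michael addition (6-endo-trig), in which the quinuclidine nitrogen activates the single free phenol and the thiourea binds the enone carbonyl, should direct oxygen to one face of the beta carbon and set C2 as S (a calibration run settling which pseudoenantiomer is used), and as only the para oxygen is free the 6-linked flavanone alone can form.

Step 15
Reactants: 26 (2S)-hexakis(methoxymethyl) ether of the target flavanone–flavone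
Product: 27 target, (2S)-naringenin-(6→8'')-apigenin
Conditions: 3 M aq. HCl–MeOH (1:5), 50 °C
Reagents that add atoms: none
Why: Acid-catalysed acetal exchange with methanol removes all six MOM groups, and since flavanone ring opening needs base or much harsher acid, the C2 configuration and the 6,8''-linkage should be retained.

Compound list
1 | apigenin, 5,7-dihydroxy-2-(4-hydroxyphenyl)-4H-chromen-4-one | O=c1cc(-c2ccc(O)cc2)oc2cc(O)cc(O)c12 | starting material
2 | allyl bromide | C=CCBr | starting material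
3 | 7''-O-allylapigenin, 7-(allyloxy)-5-hydroxy-2-(4-hydroxyphenyl)-4H-chromen-4-one | O=c1cc(-c2ccc(O)cc2)oc2cc(OCC=C)cc(O)c12 | intermediate
4 | Claisen dienone, 8-allyl-5-hydroxy-2-(4-hydroxyphenyl)-8H-chromene-4,7-dione (racemic; not isolated) | C=CCC1C(=O)C=C(O)C2=C1OC(=CC2=O)c1ccc(O)cc1 | intermediate
5 | 8''-allylapigenin, 8-allyl-5,7-dihydroxy-2-(4-hydroxyphenyl)-4H-chromen-4-one | C=CCc1c(O)cc(O)c2c(=O)cc(-c3ccc(O)cc3)oc12 | intermediate
6 | 8''-allyl-5'',7'',4'''-tris(methoxymethyl)apigenin | C=CCc1c(OCOC)cc(OCOC)c2c(=O)cc(-c3ccc(OCOC)cc3)oc12 | intermediate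
7 | 8''-(2,3-dihydroxypropyl)-5'',7'',4'''-tris(methoxymethyl)apigenin (racemic; not isolated) | OCC(O)Cc1c(OCOC)cc(OCOC)c2c(=O)cc(-c3ccc(OCOC)cc3)oc12 | intermediate
8 | (tris-MOM-apigenin-8''-yl)acetaldehyde | O=CCc1c(OCOC)cc(OCOC)c2c(=O)cc(-c3ccc(OCOC)cc3)oc12 | intermediate
9 | methyl acetoacetate | COC(=O)CC(C)=O | starting material
10 | sodium lithium bis-enolate (dianion) of methyl acetoacetate (not isolated) | [Na+].[Li+].C=C([O-])C=C([O-])OC | intermediate
11 | methyl 5-hydroxy-3-oxo-6-(tris-MOM-apigenin-8''-yl)hexanoate (racemic at C5) | COC(=O)CC(=O)CC(O)Cc1c(OCOC)cc(OCOC)c2c(=O)cc(-c3ccc(OCOC)cc3)oc12 | intermediate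
12 | methyl 3,5-dioxo-6-(tris-MOM-apigenin-8''-yl)hexanoate (key-step precursor) | COC(=O)CC(=O)CC(=O)Cc1c(OCOC)cc(OCOC)c2c(=O)cc(-c3ccc(OCOC)cc3)oc12 | intermediate
13 | 2-(tris-MOM-apigenin-8''-yl)cyclohexane-1,3,5-trione (not isolated) | O=C1CC(=O)C(c2c(OCOC)cc(OCOC)c3c(=O)cc(-c4ccc(OCOC)cc4)oc23)C(=O)C1 | intermediate
14 | 8''-(2,4,6-trihydroxyphenyl)-5'',7'',4'''-tris(methoxymethyl)apigenin (key-step product) | Oc1cc(O)c(-c2c(OCOC)cc(OCOC)c3c(=O)cc(-c4ccc(OCOC)cc4)oc23)c(O)c1 | intermediate
15 | 8''-[2,6-dihydroxy-4-(triisopropylsilyloxy)phenyl]-5'',7'',4'''-tris(methoxymethyl)apigenin | CC(C)[Si](C(C)C)(C(C)C)Oc1cc(O)c(-c2c(OCOC)cc(OCOC)c3c(=O)cc(-c4ccc(OCOC)cc4)oc23)c(O)c1 | intermediate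
16 | 8''-[2,6-bis(methoxymethoxy)-4-(triisopropylsilyloxy)phenyl]-5'',7'',4'''-tris(methoxymethyl)apigenin | CC(C)[Si](C(C)C)(C(C)C)Oc1cc(OCOC)c(-c2c(OCOC)cc(OCOC)c3c(=O)cc(-c4ccc(OCOC)cc4)oc23)c(OCOC)c1 | intermediate
17 | tetrabutylammonium 3,5-bis(methoxymethoxy)-4-(tris-MOM-apigenin-8''-yl)phenoxide (not isolated) | [O-]c1cc(OCOC)c(-c2c(OCOC)cc(OCOC)c3c(=O)cc(-c4ccc(OCOC)cc4)oc23)c(OCOC)c1.CCCC[N+](CCCC)(CCCC)CCCC | intermediate
18 | 8''-[4-hydroxy-3-iodo-2,6-bis(methoxymethoxy)phenyl]-5'',7'',4'''-tris(methoxymethyl)apigenin | Oc1cc(OCOC)c(-c2c(OCOC)cc(OCOC)c3c(=O)cc(-c4ccc(OCOC)cc4)oc23)c(OCOC)c1I | intermediate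
19 | tributyl(1-ethoxyvinyl)stannane | CCCC[Sn](CCCC)(CCCC)C(=C)OCC | starting material
20 | 8''-[3-(1-ethoxyvinyl)-4-hydroxy-2,6-bis(methoxymethoxy)phenyl]-5'',7'',4'''-tris(methoxymethyl)apigenin (not isolated) | CCOC(=C)c1c(O)cc(OCOC)c(-c2c(OCOC)cc(OCOC)c3c(=O)cc(-c4ccc(OCOC)cc4)oc23)c1OCOC | intermediate
21 | 8''-[3-acetyl-4-hydroxy-2,6-bis(methoxymethoxy)phenyl]-5'',7'',4'''-tris(methoxymethyl)apigenin | CC(=O)c1c(O)cc(OCOC)c(-c2c(OCOC)cc(OCOC)c3c(=O)cc(-c4ccc(OCOC)cc4)oc23)c1OCOC | intermediate
22 | 4-hydroxybenzaldehyde | O=Cc1ccc(O)cc1 | starting material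
23 | 4-(methoxymethoxy)benzaldehyde | COCOc1ccc(C=O)cc1 | intermediate
24 | aldol adduct, 3-hydroxy-1-[6-hydroxy-2,4-bis(methoxymethoxy)-3-(tris-MOM-apigenin-8''-yl)phenyl]-3-[4-(methoxymethoxy)phenyl]propan-1-one (racemic; not isolated) | COCOc1ccc(C(O)CC(=O)c2c(O)cc(OCOC)c(-c3c(OCOC)cc(OCOC)c4c(=O)cc(-c5ccc(OCOC)cc5)oc34)c2OCOC)cc1 | intermediate
25 | (E)-1-[6-hydroxy-2,4-bis(methoxymethoxy)-3-(tris-MOM-apigenin-8''-yl)phenyl]-3-[4-(methoxymethoxy)phenyl]prop-2-en-1-one | COCOc1ccc(/C=C/C(=O)c2c(O)cc(OCOC)c(-c3c(OCOC)cc(OCOC)c4c(=O)cc(-c5ccc(OCOC)cc5)oc34)c2OCOC)cc1 | intermediate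
26 | (2S)-5,7-bis(methoxymethoxy)-2-[4-(methoxymethoxy)phenyl]-6-(tris-MOM-apigenin-8''-yl)chroman-4-one | O=C1C[C@@H](c2ccc(OCOC)cc2)Oc2cc(OCOC)c(-c3c(OCOC)cc(OCOC)c4c(=O)cc(-c5ccc(OCOC)cc5)oc34)c(OCOC)c21 | intermediate
27 | (2S)-naringenin-(6→8'')-apigenin, CNP0154104.1 | O=C1C[C@@H](c2ccc(O)cc2)Oc2cc(O)c(-c3c(O)cc(O)c4c(=O)cc(-c5ccc(O)cc5)oc34)c(O)c21 | target

Total step count: 15. Longest linear sequence: 14 steps (steps 1–11 and 13–15; step 12 is a one-step side branch).

Steps most likely to fail

1. Step 7 (key step). The benzylic C6 position is the least acidic of the three methylenes, so the closure may stall with the material resting as its lactone, or the diketone may fragment by retro-Claisen cleavage. In that case the C6–C8'' bond is made by cross-coupling instead of by ring construction. Setting out from apigenin 1, exhaustive protection (NaH, MOMCl, DMF) should give 5'',7'',4'''-tris(methoxymethyl)apigenin F1, which is iodinated at C8'', the position usually attacked in 5,7-dialkoxyflavones (NIS, DMF, 40 °C), to 8''-iodo-5'',7'',4'''-tris(methoxymethyl)apigenin F2. Commercial 1,3,5-tris(benzyloxy)benzene is brominated (NBS, CH2Cl2, 0 °C) to 2-bromo-1,3,5-tris(benzyloxy)benzene F3 and converted by Miyaura borylation (B2pin2, Pd(OAc)2, SPhos, KOAc, dioxane, 90 °C) into 2,4,6-tris(benzyloxy)phenylboronic acid pinacol ester F4. Suzuki–Miyaura coupling of F2 with F4 (Pd(OAc)2, SPhos, K3PO4, toluene–H2O, 100 °C) should give 8''-[2,4,6-tris(benzyloxy)phenyl]-5'',7'',4'''-tris(methoxymethyl)apigenin F5, and hydrogenolysis (H2, Pd/C, EtOAc–MeOH) returns to the route at triol 14.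

2. Step 8. Silylation may not discriminate the para hydroxyl from the flanking pair well enough, giving regioisomeric or doubly silylated ethers. Steric discrimination is then replaced by chelation control after the acetyl group is in place. Setting out from triol 14, mono-iodination (I2, NaHCO3, THF–H2O, 0 °C) should give 8''-(3-iodo-2,4,6-trihydroxyphenyl)-5'',7'',4'''-tris(methoxymethyl)apigenin F6. Stille coupling with 19 (PdCl2(PPh3)2, dioxane, 90 °C) gives 8''-[3-(1-ethoxyvinyl)-2,4,6-trihydroxyphenyl]-5'',7'',4'''-tris(methoxymethyl)apigenin F7, hydrolysed in a citric acid work-up to 8''-(3-acetyl-2,4,6-trihydroxyphenyl)-5'',7'',4'''-tris(methoxymethyl)apigenin F8. TBSCl (2.2 equiv, imidazole, DMF) should silylate the two more accessible hydroxyls and spare the one wedged between acetyl and flavone, giving 8''-[3-acetyl-4,6-bis(tert-butyldimethylsilyloxy)-2-hydroxyphenyl]-5'',7'',4'''-tris(methoxymethyl)apigenin F9. Forcing MOM protection (MOMCl, i-Pr2NEt, NaI, DME, 60 °C) then gives 8''-[3-acetyl-4,6-bis(tert-butyldimethylsilyloxy)-2-(methoxymethoxy)phenyl]-5'',7'',4'''-tris(methoxymethyl)apigenin F10, and TBAF gives 8''-[3-acetyl-4,6-dihydroxy-2-(methoxymethoxy)phenyl]-5'',7'',4'''-tris(methoxymethyl)apigenin F11. In F11 the hydroxyl ortho to the acetyl group is chelated, so one equivalent of MOMCl with i-Pr2NEt should protect only the other one, which rejoins the route at ketone 21.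

3. Step 14. The catalyst may give poor facial selectivity, or the product may racemise through reversible ring opening under the basic catalyst. The stereocentre is then secured by kinetic resolution. Setting out from chalcone 25, NaOAc in EtOH at 78 °C should give racemic 5,7-bis(methoxymethoxy)-2-[4-(methoxymethoxy)phenyl]-6-(tris-MOM-apigenin-8''-yl)chroman-4-one F12. Asymmetric transfer hydrogenation with RuCl[(R,R)-TsDPEN](p-cymene) and HCO2H–Et3N in EtOAc at 25 °C, stopped near half conversion, should reduce the 2R ketone to the (2R,4R)-cis-flavan-4-ol hexakis(methoxymethyl) ether F13 and leave the 2S ketone, which is separated by chromatography and is 26.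

Further compounds
F1 | step 7 | 5'',7'',4'''-tris(methoxymethyl)apigenin | COCOc1ccc(-c2cc(=O)c3c(OCOC)cc(OCOC)cc3o2)cc1
F2 | step 7 | 8''-iodo-5'',7'',4'''-tris(methoxymethyl)apigenin | COCOc1ccc(-c2cc(=O)c3c(OCOC)cc(OCOC)c(I)c3o2)cc1
F3 | step 7 | 2-bromo-1,3,5-tris(benzyloxy)benzene | Brc1c(OCc2ccccc2)cc(OCc2ccccc2)cc1OCc1ccccc1
F4 | step 7 | 2,4,6-tris(benzyloxy)phenylboronic acid pinacol ester | CC1(C)OB(OC1(C)C)c1c(OCc2ccccc2)cc(OCc2ccccc2)cc1OCc1ccccc1
F5 | step 7 | 8''-[2,4,6-tris(benzyloxy)phenyl]-5'',7'',4'''-tris(methoxymethyl)apigenin | COCOc1ccc(-c2cc(=O)c3c(OCOC)cc(OCOC)c(-c4c(OCc5ccccc5)cc(OCc5ccccc5)cc4OCc4ccccc4)c3o2)cc1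
F6 | step 8 | 8''-(3-iodo-2,4,6-trihydroxyphenyl)-5'',7'',4'''-tris(methoxymethyl)apigenin | Oc1cc(O)c(-c2c(OCOC)cc(OCOC)c3c(=O)cc(-c4ccc(OCOC)cc4)oc23)c(O)c1I
F7 | step 8 | 8''-[3-(1-ethoxyvinyl)-2,4,6-trihydroxyphenyl]-5'',7'',4'''-tris(methoxymethyl)apigenin | CCOC(=C)c1c(O)cc(O)c(-c2c(OCOC)cc(OCOC)c3c(=O)cc(-c4ccc(OCOC)cc4)oc23)c1O
F8 | step 8 | 8''-(3-acetyl-2,4,6-trihydroxyphenyl)-5'',7'',4'''-tris(methoxymethyl)apigenin | CC(=O)c1c(O)cc(O)c(-c2c(OCOC)cc(OCOC)c3c(=O)cc(-c4ccc(OCOC)cc4)oc23)c1O
F9 | step 8 | 8''-[3-acetyl-4,6-bis(tert-butyldimethylsilyloxy)-2-hydroxyphenyl]-5'',7'',4'''-tris(methoxymethyl)apigenin | CC(=O)c1c(O[Si](C)(C)C(C)(C)C)cc(O[Si](C)(C)C(C)(C)C)c(-c2c(OCOC)cc(OCOC)c3c(=O)cc(-c4ccc(OCOC)cc4)oc23)c1O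
F10 | step 8 | 8''-[3-acetyl-4,6-bis(tert-butyldimethylsilyloxy)-2-(methoxymethoxy)phenyl]-5'',7'',4'''-tris(methoxymethyl)apigenin | CC(=O)c1c(O[Si](C)(C)C(C)(C)C)cc(O[Si](C)(C)C(C)(C)C)c(-c2c(OCOC)cc(OCOC)c3c(=O)cc(-c4ccc(OCOC)cc4)oc23)c1OCOC
F11 | step 8 | 8''-[3-acetyl-4,6-dihydroxy-2-(methoxymethoxy)phenyl]-5'',7'',4'''-tris(methoxymethyl)apigenin | CC(=O)c1c(O)cc(O)c(-c2c(OCOC)cc(OCOC)c3c(=O)cc(-c4ccc(OCOC)cc4)oc23)c1OCOC
F12 | step 14 | racemic 5,7-bis(methoxymethoxy)-2-[4-(methoxymethoxy)phenyl]-6-(tris-MOM-apigenin-8''-yl)chroman-4-one | O=C1CC(c2ccc(OCOC)cc2)Oc2cc(OCOC)c(-c3c(OCOC)cc(OCOC)c4c(=O)cc(-c5ccc(OCOC)cc5)oc34)c(OCOC)c21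
F13 | step 14 | (2R,4R)-5,7-bis(methoxymethoxy)-2-[4-(methoxymethoxy)phenyl]-6-(tris-MOM-apigenin-8''-yl)chroman-4-ol | O[C@@H]1C[C@H](c2ccc(OCOC)cc2)Oc2cc(OCOC)c(-c3c(OCOC)cc(OCOC)c4c(=O)cc(-c5ccc(OCOC)cc5)oc34)c(OCOC)c21
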